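The readings were computed with made-up constants; noise was put on by code.

If the dusk run is a guide, the excess of left-handed product over right-handed product sinks as conversion climbs, from a reading of 50.4 % at 10.0 s to 44.7 % at 50.0 s, so maple and birch are to be judged by where each flask stops.

the same everywhere: catalyst 25 µM

| charge | left-handed substrate | right-handed substrate | solid reagent | protic impurity | remark | time |
|---|---|---|---|---|---|---|
| dusk | 0.75 mM | 0.75 mM | 0.75 mM | 0.050 mM | run made earlier |  |
| maple | 0.50 mM | 0.50 mM | 0.750 mM | 0.0500 mM |  | 4.0 min |
| birch | 0.50 mM | 0.50 mM | 0.750 mM | 0.200 mM |  | 4.0 min |

dusk run (percent of the left-handed substrate and right-handed substrate together charged)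

| time / s | left-handed product / % | right-handed product / % |
|---|---|---|
| 10.0 | 19.1 | 6.3 |
| 12.0 | 23.2 | 7.4 |
| 20.0 | 26.3 | 9.2 |
| 30.0 | 29.6 | 10.9 |
| 50.0 | 30.9 | 11.8 |

(readings scatter by 0.5 percentage points)

- the winner by excess of left-handed product over right-handed product in the product; "neither" if no more than 2 percentage points parts them (maple / birch / neither)
- excess of left-handed product over right-handed product in the product at the end, maple
- excess of left-handed product over right-handed product in the product at the end, birch

- catalyst is single-handed; left-handed substrate and right-handed substrate are mirror images of each other, charged as a racemate, each of them at the stated concentration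
- solid, in amounts per volume of the solution: solid reagent
- what was read earlier has a scatter of 0.5 percentage points, one standard deviation
- at the start none of the solid reagent is in solution
- an excess is below zero if the other one leads
- no earlier run changes the charge of protic impurity; that part of a forecast is a guess

The solid reagent in maple and in birch, 0.750 mM, is less than the 1.00 mM of the two substrates together, so it is the limiting reagent, but the protic impurity may take a share of it. Counting one solid reagent per protic impurity gives birch 55.0 % and maple 70.0 % as the reagent budget, meaning the solid reagent charge less the impurity charge, over both substrates charged. For dusk the same count gives 46.7 %, and its last reading of 42.7 % had risen 2.2 percentage points since 30.0 s, so dusk does not contradict the count, but with a single impurity charge on hand the ratio remains a guess. Birch, with the lower budget, should keep the larger excess.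

The forecast names birch, with 33 % for maple and 46 % for birch: “That suggests about two reagent per impurity, though one-to-one (46.7%) isn't fully excluded.” The count here parts from it and takes the forecast's one-to-one figures instead, 30 for maple and 39.5 for birch.

Birch gives 39.1 % and maple 32.0 %, so birch leads as forecast, with birch 6.9 points below the forecast. In birch, 0.169 mM of quenched reagent stands against 0.169 mM of protic impurity gone, which is one reagent for each. The budget of 55.0 % sits below the 57.5 % reacted in birch, and with the quenched reagent in place of the impurity charge it reads 58.1 %, the gap being the 0.00634 mM that birch still holds as partner and dormant form at 4.00 min.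

    partner + protic impurity → quenched reagent (k = 550 M⁻¹ s⁻¹)
    solid reagent ⇌ partner, rate k2*(cs2 - [partner]) while solid is left; crystals form when [partner] > cs2 (solubility = 0.450 mM, k = 0.180 s⁻¹)
    partner + catalyst + left-handed substrate → catalyst + left-handed product (k = 1.90 × 10⁷ M⁻² s⁻¹)
    partner + catalyst + right-handed substrate → catalyst + right-handed product (k = 5.10 × 10⁶ M⁻² s⁻¹)
    partner ⇌ dormant form (K = 3.70, k = 0.130 s⁻¹)

A neighbour of maple charged with 0.30 mM of solid reagent has a budget of 25.0 %, lower than maple's, which points to a larger excess. That flask reaches 27.6 % of product and an excess of 51.1 %.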